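Everything rests on opening ring A at the C3–C4 bond. C4, a quaternary carbon with two methyl groups, is bonded to the ring-fusion methine C5; this pair is latent in (R)-carvone as an isopropenyl group on the stereocentre, while the methylated enone of carvone already holds C17, C7=C8 and C9 of ring B. A single hydrogen-atom-transfer step converts the isopropenyl group into the tertiary C4 radical, which adds 6-endo to a vinyl ketone attached at C10, closing ring A as a trans-decalin-1,9-dione. The precursor is (R)-carvone whose α′-carbon (future C10) bears a methyl group cis and an acryloyl group trans to the isopropenyl group.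

Key step: step 4

Remarks: ring carbons are numbered as in labdanes throughout (C17 = methyl on C8, C20 = methyl on C10); α is the face of H-5, β the face of C20. The C1 alcohol and the C9 carbinol met on the way are drawn as the expected major epimers; both centres lose their configuration later. (4-Bromobut-1-yn-1-yl)trimethylsilane is assumed to be commercially available.

Step 1
Reactants: 1 (R)-(−)-carvone
Product: 3 trans-6-methylcarvone [(5R,6S)-2,6-dimethyl-5-(prop-1-en-2-yl)cyclohex-2-en-1-one; minor cis epimer carried along], via carvone lithium dienolate 2 (not isolated)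
Conditions: LiN(i-Pr)2, THF, −78 °C; MeI, −78 → −20 °C
Reagents that add atoms: iodomethane, CI
Why: Kinetic α′-deprotonation gives the cross-conjugated lithium dienolate, which is C-methylated (enolate alkylation); the new centre should form mainly trans to the isopropenyl group but is flattened again in step 2, so its configuration does not matter.

Step 2
Reactants: 3 trans-6-methylcarvone; 4 acrolein
Product: 6 6-(1-hydroxyprop-2-en-1-yl)-6-methylcarvone (hydroxyallyl group trans and methyl cis to the isopropenyl group; both carbinol epimers), via lithium enolate 5 (not isolated)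
Conditions: LiN(i-Pr)2, THF, −78 °C; acrolein, −78 °C; AcOH quench at −78 °C
Reagents that add atoms: none
Why: The fully substituted lithium enolate should add 1,2 to acrolein (aldol addition) on the face opposite the neighbouring isopropenyl group, which sets the quaternary C10 with C1 trans and the C20 methyl cis to that group; the cold acidic quench guards against retro-aldol cleavage.

Step 3
Reactants: 6 aldol adduct
Product: 7 6-acryloyl-6-methyl-(R)-carvone (acryloyl trans and methyl cis to the isopropenyl group)
Conditions: Dess–Martin periodinane, CH2Cl2, 0 °C → rt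
Reagents that add atoms: none
Why: Dess–Martin oxidation converts the secondary allylic alcohol into the vinyl ketone under near-neutral conditions, so the β-hydroxy ketone is not exposed to retro-aldol cleavage and the quaternary C10 cannot epimerise.

Step 4
Reactants: 7 6-acryloyl-6-methyl-(R)-carvone
Product: 8 trans-fused 2,5,5,8a-tetramethyl-4,4a,5,6,7,8a-hexahydronaphthalene-1,8-dione (labdane numbering: 1,9-dione with C7=C8; 5α-H; 10β-CH3; gem-dimethyl C4)
Conditions: Fe(acac)3 (0.3 equiv), PhSiH3, EtOH/ethylene glycol (5:1), 0.02 M, 60 °C
Reagents that add atoms: none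
Why: A trivalent iron hydride formed from Fe(acac)3 and PhSiH3 in ethanol transfers a hydrogen atom to the terminal CH2 of the electron-rich isopropenyl group, giving the tertiary C4 radical that already carries both methyl groups; this radical adds to the unsubstituted β-carbon C3 of the vinyl ketone, and the α-keto radical at C2 is reduced by divalent iron to the enolate and protonated by ethanol, which returns trivalent iron. The closest known reaction type is the iron-mediated hydrogen-atom-transfer reductive coupling of 1,1-disubstituted alkenes with enones (Giese-type radical conjugate addition), known in inter- and intramolecular form. Ring A closes in the 6-endo-trig mode. No new stereocentre is created (C4 carries two methyls, C2 and C3 are methylenes), and the trans ring fusion is already fixed because the C5 and C10 arms are trans-diequatorial on ring B, so the tether can only close to the trans-decalin with C20 axial. The step needs hydrogen-atom transfer to the isopropenyl alkene in the presence of two enones and 6-endo rather than 5-exo closure. Both follow from polarity: the hydridic hydrogen atom goes to the electron-rich alkene, and the nucleophilic tertiary radical prefers the electron-poor terminus C3 (giving a stabilised α-keto radical) over C2 (which would leave a primary radical), while the ring enone is out of reach because attack at C7 or C8 would need a four-membered or bridged five-membered ring.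

Step 5
Reactants: 8 trans-decalin-1,9-dione
Product: 9 trans-fused 8-hydroxy-2,5,5,8a-tetramethyl-4a,5,6,7,8,8a-hexahydronaphthalen-1(4H)-one (labdane numbering: 1β-OH; 7-en-9-one)
Conditions: NaBH4 (0.3 equiv), MeOH/CH2Cl2, −78 → −40 °C
Reagents that add atoms: none
Why: Chemoselective borohydride reduction, since the saturated C1 ketone is more electrophilic than the cross-conjugated α-methylated C9 enone (the selectivity familiar from Wieland–Miescher-type diones); axial hydride delivery anti to the C10 methyl should give the equatorial 1β-alcohol, whose configuration is irrelevant because C1 becomes CH2.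

Step 6
Reactants: 9 1β-hydroxy enone
Product: 10 O-(imidazol-1-ylthiocarbonyl) derivative of 9
Conditions: 1,1′-thiocarbonyldiimidazole, DMAP (cat.), ClCH2CH2Cl, 70 °C
Reagents that add atoms: 1,1′-thiocarbonyldiimidazole, S=C(n1ccnc1)n1ccnc1
Why: Thioacylation of the hindered secondary alcohol with a neutral acyl-transfer reagent gives the Barton–McCombie substrate without forming an alkoxide, which avoids retro-aldol opening of the β-hydroxy ketone.

Step 7
Reactants: 10 thiocarbonylimidazolide
Product: 11 trans-fused 2,5,5,8a-tetramethyl-4a,5,6,7,8,8a-hexahydronaphthalen-1(4H)-one (labdane numbering: 7-en-9-one; C1 = CH2)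
Conditions: Bu3SnH (0.3 M), AIBN (cat.), toluene, 100 °C
Reagents that add atoms: none
Why: Barton–McCombie deoxygenation, in which the stannyl radical adds to sulfur, β-scission releases the secondary C1 radical and hydrogen transfer from concentrated Bu3SnH should outrun any 1,2-acyl shift of this β-keto radical (Dowd–Beckwith-type), leaving the enone untouched.

Step 8
Reactants: 11 bicyclic enone; 12 (4-bromobut-1-yn-1-yl)trimethylsilane
Product: 14 9-hydroxy-14-(trimethylsilyl)-15,16-dinorlabd-7-en-13-yne (tertiary allylic alcohol; 9β-OH and α side chain expected), via Grignard reagent 13 (not isolated)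
Conditions: 12, Mg, THF, 40 °C; CeCl3 (anhydrous), THF, −78 °C; then 11, −78 → 0 °C; aq. NH4Cl
Reagents that add atoms: none
Why: The Grignard reagent activated by CeCl3 (organocerium conditions) should add 1,2 to the hindered non-enolisable C9 ketone while γ-deprotonation and conjugate addition are suppressed; attack anti to the axial C10 methyl is expected, but this centre is erased in step 9.

Step 9
Reactants: 14 tertiary allylic alcohol
Product: 15 14-(trimethylsilyl)-15,16-dinorlabd-8-en-13-yn-7-one
Conditions: pyridinium chlorochromate, 4 Å molecular sieves, CH2Cl2, rt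
Reagents that add atoms: pyridinium chlorochromate (its oxo oxygen ends on C7 through the [3,3] shift), [O-][Cr](=O)(=O)Cl.c1cc[nH+]cc1
Why: Babler–Dauben oxidative transposition, in which the chromate ester of the tertiary allylic alcohol undergoes a [3,3] shift to the less hindered C7 and is oxidised there, giving the 8-en-7-one with the side chain on the alkene.

Step 10
Reactants: 15 transposed enone
Product: 16 14-(trimethylsilyl)-15,16-dinorlabd-8-en-13-yn-7β-ol
Conditions: NaBH4, CeCl3·7H2O, MeOH, −78 → 0 °C
Reagents that add atoms: none
Why: Luche reduction gives clean 1,2-reduction, and axial hydride delivery on the α-face of the half-chair (the β-face carries the angular C10 methyl) should set the new C7 centre as the pseudo-equatorial 7β-alcohol.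

Step 11
Reactants: 16 7β-allylic alcohol
Product: 19 14-(trimethylsilyl)-15,16-dinorlabd-7-en-13-yne (9α-H; side chain β), via sulfonylhydrazine 17 (not isolated), via allylic diazene 18 (not isolated)
Conditions: 2-nitrobenzenesulfonylhydrazide, PPh3, DEAD, N-methylmorpholine, −30 °C; then rt
Reagents that add atoms: none
Why: Reductive 1,3-transposition through an allylic diazene, in which Mitsunobu displacement inverts C7 (7α-N), loss of arenesulfinic acid gives the 7α-diazene and its retro-ene loss of N2 delivers hydrogen suprafacially to the α-face of C9 while the alkene moves to C7=C8, so the C9 centre (9α-H, equatorial β side chain) is set by the C7 configuration.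

Step 12
Reactants: 19 silylated enyne
Product: 21 15,16-dinorlabd-7-en-13-yn-17-ol, via silylated allylic alcohol 20 (not isolated)
Conditions: SeO2 (cat.), t-BuOOH, CH2Cl2, 0 °C → rt; aqueous work-up; then K2CO3, MeOH, rt
Reagents that add atoms: selenium dioxide (oxygen carrier), O=[Se]=O; tert-butyl hydroperoxide (terminal oxygen source), CC(C)(C)OO
Why: Riley-type allylic oxidation, in which the ene reaction at the only alkene places selenium on C7 and takes hydrogen from the C17 methyl (the unhindered allylic group on the more substituted alkene carbon) and the [2,3] shift returns C7=C8 with oxygen on C17; the silylalkyne is inert and methanolic K2CO3 then cleaves the C–Si bond.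

Step 13
Reactants: 21 terminal alkyne
Product: 23 (13E)-labda-7,13-diene-15,17-diol, via alkenylalane 22 (not isolated)
Conditions: AlMe3, Cp2ZrCl2 (0.25 equiv), CH2Cl2, 0 °C → rt; evaporate; n-BuLi, THF, −78 → 0 °C; (CH2O)n, rt; aq. potassium sodium tartrate
Reagents that add atoms: trimethylaluminium, C[Al](C)C; formaldehyde (from paraformaldehyde), C=O
Why: Zirconium-catalysed carboalumination adds methyl and aluminium syn across the terminal alkyne (methyl to C13, aluminium to C14), which fixes the E geometry of C13=C14, and the alkenylalanate formed with n-BuLi is hydroxymethylated by formaldehyde with retention while the 17-hydroxyl is carried as its aluminium alkoxide.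

Step 14
Reactants: 23 (13E)-labda-7,13-diene-15,17-diol
Product: 24 (13E)-labda-7,13-diene-15,17-diyl diacetate, (5S,9R,10S), the target
Conditions: Ac2O, pyridine, DMAP (cat.), CH2Cl2, rt
Reagents that add atoms: acetic anhydride, CC(=O)OC(C)=O
Why: Nucleophile-catalysed acetylation of both primary allylic alcohols should give the diacetate without touching any stereocentre or alkene.

Compound list
1 | (R)-(−)-carvone | CC1=CC[C@@H](C(C)=C)CC1=O | starting material
2 | kinetic lithium dienolate of carvone | CC1=CC[C@@H](C(C)=C)C=C1O[Li] | intermediate (not isolated)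
3 | trans-6-methylcarvone, (5R,6S)-2,6-dimethyl-5-(prop-1-en-2-yl)cyclohex-2-en-1-one | CC1=CC[C@@H](C(C)=C)[C@H](C)C1=O | intermediate
4 | acrolein | C=CC=O | starting material
5 | lithium enolate of 3 | CC1=CC[C@@H](C(C)=C)C(C)=C1O[Li] | intermediate (not isolated)
6 | 6-(1-hydroxyprop-2-en-1-yl)-6-methylcarvone, hydroxyallyl trans and methyl cis to isopropenyl, carbinol epimers | C=CC(O)[C@]1(C)C(=O)C(C)=CC[C@H]1C(C)=C | intermediate
7 | 6-acryloyl-6-methyl-(R)-carvone, acryloyl trans and methyl cis to isopropenyl | C=CC(=O)[C@]1(C)C(=O)C(C)=CC[C@H]1C(C)=C | intermediate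
8 | trans-fused 2,5,5,8a-tetramethyl-4,4a,5,6,7,8a-hexahydronaphthalene-1,8-dione (1,9-dione, C7=C8) | CC1=CC[C@H]2C(C)(C)CCC(=O)[C@]2(C)C1=O | intermediate
9 | 1β-hydroxy-7-en-9-one (trans-fused 8-hydroxy-2,5,5,8a-tetramethyl-4a,5,6,7,8,8a-hexahydronaphthalen-1(4H)-one) | CC1=CC[C@H]2C(C)(C)CC[C@@H](O)[C@]2(C)C1=O | intermediate
10 | O-(imidazol-1-ylthiocarbonyl) derivative of 9 | CC1=CC[C@H]2C(C)(C)CC[C@@H](OC(=S)n3ccnc3)[C@]2(C)C1=O | intermediate
11 | trans-fused 2,5,5,8a-tetramethyl-4a,5,6,7,8,8a-hexahydronaphthalen-1(4H)-one (7-en-9-one) | CC1=CC[C@H]2C(C)(C)CCC[C@]2(C)C1=O | intermediate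
12 | (4-bromobut-1-yn-1-yl)trimethylsilane | C[Si](C)(C)C#CCCBr | starting material
13 | [4-(trimethylsilyl)but-3-yn-1-yl]magnesium bromide | C[Si](C)(C)C#CCC[Mg]Br | intermediate (not isolated)
14 | 9-hydroxy-14-(trimethylsilyl)-15,16-dinorlabd-7-en-13-yne, 9β-OH | C[Si](C)(C)C#CCC[C@]1(O)C(C)=CC[C@H]2C(C)(C)CCC[C@]12C | intermediate
15 | 14-(trimethylsilyl)-15,16-dinorlabd-8-en-13-yn-7-one | C[Si](C)(C)C#CCCC1=C(C)C(=O)C[C@H]2C(C)(C)CCC[C@]12C | intermediate
16 | 14-(trimethylsilyl)-15,16-dinorlabd-8-en-13-yn-7β-ol | C[Si](C)(C)C#CCCC1=C(C)[C@@H](O)C[C@H]2C(C)(C)CCC[C@]12C | intermediate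
17 | 7α-[1-(2-nitrobenzenesulfonyl)hydrazin-1-yl] derivative | C[Si](C)(C)C#CCCC1=C(C)[C@H](N(N)S(=O)(=O)c3ccccc3[N+](=O)[O-])C[C@H]2C(C)(C)CCC[C@]12C | intermediate (not isolated)
18 | 7α-diazenyl derivative (allylic diazene) | C[Si](C)(C)C#CCCC1=C(C)[C@H](N=N)C[C@H]2C(C)(C)CCC[C@]12C | intermediate (not isolated)
19 | 14-(trimethylsilyl)-15,16-dinorlabd-7-en-13-yne, 9α-H | C[Si](C)(C)C#CCC[C@H]1C(C)=CC[C@H]2C(C)(C)CCC[C@]12C | intermediate
20 | 14-(trimethylsilyl)-15,16-dinorlabd-7-en-13-yn-17-ol | C[Si](C)(C)C#CCC[C@H]1C(CO)=CC[C@H]2C(C)(C)CCC[C@]12C | intermediate (not isolated)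
21 | 15,16-dinorlabd-7-en-13-yn-17-ol | C#CCC[C@H]1C(CO)=CC[C@H]2C(C)(C)CCC[C@]12C | intermediate
22 | (13E)-14-(dimethylalumanyl)-15-norlabda-7,13-dien-17-ol dimethylaluminium alkoxide | C[Al](C)/C=C(\C)CC[C@H]1C(CO[Al](C)C)=CC[C@H]2C(C)(C)CCC[C@]12C | intermediate (not isolated)
23 | (13E)-labda-7,13-diene-15,17-diol | OC/C=C(\C)CC[C@H]1C(CO)=CC[C@H]2C(C)(C)CCC[C@]12C | intermediate
24 | (13E)-labda-7,13-diene-15,17-diyl diacetate, (5S,9R,10S) | CC(=O)OC/C=C(\C)CC[C@H]1C(COC(C)=O)=CC[C@H]2C(C)(C)CCC[C@]12C | target

Total step count: 14. Longest linear sequence: 14 steps from 1 to 24; 4 and 12 are used as purchased.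

Steps most likely to fail

Step 4. The iron hydride may reduce the vinyl ketone by simple conjugate reduction, or intermolecular radical addition may compete with ring closure, so that ring A does not form cleanly. The fallback generates the same radical from a discrete halide instead of by hydrogen-atom transfer. Setting out from 7, HBr in AcOH at 0 °C should add in the Markovnikov sense to the isopropenyl group and also to the vinyl ketone, giving the bis(hydrobromide) F1. Et3N in CH2Cl2 would re-form the enone by elimination of the β-bromo ketone and leave the tertiary bromide vinyl ketone F2. Slow addition of Bu3SnH with AIBN in toluene at 80 °C should then abstract bromine, and the tertiary C4 radical closes ring A 6-endo, rejoining the route at 8.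

Step 11. Mitsunobu displacement at the hindered allylic C7 may be slow and give way to ionisation or elimination, which would erode the configuration that is relayed to C9. The fallback replaces the diazene by palladium-catalysed formate hydrogenolysis. From 16, acetic formic anhydride and pyridine should give the 7β-formate F3. Pd(OAc)2 and PBu3 in dioxane (zerovalent palladium formed in the flask) would ionise it with inversion, placing palladium on the α-face. After loss of CO2 the palladium hydride should deliver hydrogen from that face to the more substituted allyl terminus C9, giving 19 directly.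

Step 12. The ene step may lack site selectivity (abstraction at C9–H or C6), and C17 may be over-oxidised to the enal; the latter would be corrected by adding NaBH4 to the methanolic work-up. The fallback brings the oxygen in through an epoxide. From 19, mCPBA in CH2Cl2 should epoxidise the only alkene from the α-face to the 7α,8α-epoxide F4. Al(Oi-Pr)3 in refluxing toluene would isomerise it to the exocyclic allylic alcohol F5 (8(17)-en-7α-ol), and Ac2O/pyridine then gives the 7α-acetate F6. PdCl2(MeCN)2 (divalent palladium) in THF should equilibrate this by [3,3] shift to the primary allylic acetate F7 with the C7=C8 alkene. K2CO3 in MeOH finally removes acetate and silyl group together and rejoins the route at 21.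

Further compounds
F1 | step 4 | 6-(3-bromopropanoyl)-5-(2-bromopropan-2-yl)-2,6-dimethylcyclohex-2-en-1-one, bis(hydrobromide) of 7 | BrCCC(=O)[C@]1(C)C(=O)C(C)=CC[C@H]1C(C)(C)Br
F2 | step 4 | 6-acryloyl-5-(2-bromopropan-2-yl)-2,6-dimethylcyclohex-2-en-1-one | C=CC(=O)[C@]1(C)C(=O)C(C)=CC[C@H]1C(C)(C)Br
F3 | step 11 | 7β-formate of 16 | C[Si](C)(C)C#CCCC1=C(C)[C@@H](OC=O)C[C@H]2C(C)(C)CCC[C@]12C
F4 | step 12 | 7α,8α-epoxide of 19 | C[Si](C)(C)C#CCC[C@H]1[C@]2(C)O[C@@H]2C[C@H]3C(C)(C)CCC[C@]13C
F5 | step 12 | 14-(trimethylsilyl)-15,16-dinorlabd-8(17)-en-13-yn-7α-ol | C[Si](C)(C)C#CCC[C@H]1C(=C)[C@H](O)C[C@H]2C(C)(C)CCC[C@]12C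
F6 | step 12 | 7α-acetate of F5 | C[Si](C)(C)C#CCC[C@H]1C(=C)[C@H](OC(C)=O)C[C@H]2C(C)(C)CCC[C@]12C
F7 | step 12 | 14-(trimethylsilyl)-15,16-dinorlabd-7-en-13-yn-17-yl acetate | C[Si](C)(C)C#CCC[C@H]1C(COC(C)=O)=CC[C@H]2C(C)(C)CCC[C@]12C
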